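## Analysis of the target

The target 18 is 7-hydroxy-6-methoxy-3-(3,4,5-trimethoxyphenyl)-4H-chromen-4-one, an isoflavone. It consists of a benzo ring A fused to a γ-pyranone ring C (O1, C2–H, C3, C4=O), with the trimethoxyphenyl ring B on C3. The molecule is flat and has no stereocentre, so every sp3 centre that appears on the way is transient and needs no control. Sensitive points are the free 7-hydroxyl (a vinylogous acid, para to the C4 carbonyl through ring A), the electrophilic C2 of the pyranone, and four aryl methyl ethers that must survive while one oxygen at C7 is unmasked; this rules out boron- or aluminium-halide deprotections at the end. The difficulty lies in the three different oxygens on ring A: the ring oxygen at C8a, a methoxy group at C6 and a free hydroxyl at C7. On a preformed 6,7-dioxygenated ring the 7-oxygen is the more acidic and is alkylated first, so the 6-methoxy/7-hydroxy pattern runs against the intrinsic preference. The strategy rests on the arrangement of ring A: C6 (OMe) is para to C8a (O), C7 next to C6 carries the third oxygen, C5 and C8 carry hydrogen, and C4a carries the whole C4–C3–C2 chain. This is the pattern that results when a methoxy(1-alkoxyvinyl)carbene ligand on chromium, one carbonyl ligand and a terminal alkyne are joined into a phenol.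

## Retrosynthetic reasoning

Compound numbers are those of the steps below; atom numbers are those of the final chromone.

**18 ⇒ 17.** The C2=C3 double bond and the free 7-hydroxyl are traced back to the 2-methoxychroman-4-one 17, which has a tert-butyl ether on O7. One acid treatment has to remove the C2 methoxy group by β-elimination (H3 is α to the ketone and benzylic) and cleave the tert-butyl ether, while the aryl methyl ethers stay. Keeping C2 at the aldehyde oxidation level from the start means ring C needs no dehydrogenation.

**17 ⇒ 16 ⇒ 15.** The C4 ketone comes from the alcohol 16 and this from the silyl ether 15. The oxidation is placed after ring closure on purpose: once the phenol oxygen is tied up as O1 there is no free 4-methoxyphenol left for the oxidant to attack.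

**15 ⇒ 14.** The O1–C2 bond is cut. Forward, the phenol of 14 displaces one methoxy group of the side-chain acetal under mild acid, a six-membered closure onto an oxocarbenium ion. The acid must be weak enough to leave the benzylic silyl ether and the aryl tert-butyl ether intact.

**14 ⇒ 12 + 7.** Ring A is taken apart at C5–C6, C4a–C8a and C8–C8a. The carbene carbon of 12 carries the methoxy group and becomes C6, its alkoxyvinyl carbons become C7 and C8, one carbonyl ligand becomes C8a with the phenol oxygen, and the two alkyne carbons of 7 become C5 and C4a. No other cut places all three ring A oxygens, each with a different substituent, in one operation. The forward reaction has to insert the terminal alkyne with its substituted carbon next to the carbonyl-derived carbon and has to take up CO.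

**12 ⇒ 8 + 9.** The carbene complex is opened at the bond between the carbene carbon and the vinyl carbon and at the O–methyl bond. The α-metalated form of 8 adds to a carbonyl ligand of 9 and the acylmetalate is O-methylated.

**7 ⇒ 6 ⇒ 4 + 5.** The silyl ether is removed and the bond between the carbinol carbon (later C4) and the alkyne is cut, giving the aldehyde 4 and the ethynyl nucleophile 5. This cut is chosen because it delivers the terminal alkyne and the C4 oxygen together.

**4 ⇒ 3 ⇒ 2 ⇒ 1.** The aldehyde is the partial reduction product of ester 3. The acetal carbon of 3 (later C2) is introduced by C-formylation of the arylacetate 1 to 2 followed by acetalisation, so that ring B, C3 and C2 all come from one cheap ester.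

## Alternatives that were turned down

**Alternative 1:** Disconnection of C3–C4 and O1–C2 of ring C. Forward, light of about 300 nm cleaves the salicylate acetonide 7-(benzyloxy)-6-methoxy-2,2-dimethyl-4H-1,3-benzodioxin-4-one (A1). The ketene released from A1 acts as a heterodiene towards the enol ether (E)-1,2,3-trimethoxy-5-(2-methoxyethenyl)benzene (A2): the nucleophilic carbon of A2 attacks the ketene carbon and the phenolic oxygen closes on the oxocarbenium carbon, giving the racemic trans-2-methoxyisoflavanone A3.
- For: it is convergent, both aromatic rings are bought, and A3 is the benzyl analogue of 17, so the finish is equally short. The total is roughly half the steps of the chosen route; on step economy it is clearly stronger.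
- Against: A2 is an electron-rich styrene that absorbs in the same window, so E/Z isomerisation and [2+2] dimerisation compete. The ketene is intercepted by any hydroxylic impurity. The aryl ketone A3 is itself photolabile on long irradiation. A1 presupposes a ring A on which O7 and the C6 methoxy group are already told apart, so the central problem is moved into the synthesis of the starting material.
- In its place the chosen route offers a thermal ring construction in which the oxygen pattern is fixed by the mechanism.

**Alternative 2:** Disconnection of O1–C8a and C4–C4a. Forward, fluoride unmasks the aryne from 4,5-bis(benzyloxy)-2-(trimethylsilyl)phenyl trifluoromethanesulfonate (A4). The enolate oxygen of the formyl ester A5 (identical with 2) adds to it, and the aryl anion attacks the ester to close ring C, giving the bis(benzyl) isoflavone A6.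
- For: it reaches the skeleton in two steps from A4 and A5 and, because the aryne is symmetric, the annulation has no regiochemical question. It is shorter than the chosen route.
- Against: the enolate is ambident, and attack through carbon followed by acyl transfer is the usual course of β-dicarbonyl enolates with arynes, whereas oxygen attack is needed here. The symmetry that keeps the annulation clean also makes O6 and O7 identical in A6. Hydrogenolysis gives the catechol A7, whose 7-hydroxyl is the more acidic and is methylated first; the target pattern then needs a protect, methylate, deprotect detour of three steps. An unsymmetrical aryne would give regioisomers, since alkoxy groups meta and para to the aryne carbons direct weakly.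
- The chosen route answers exactly this point: methoxy at C6 and a cleavable ether at C7 are placed unambiguously.

**Alternative 3:** Disconnection of C3–C4. Forward, an N-heterocyclic carbene (from a thiazolium or triazolium salt and an amine base) converts the aldehyde of 4-(benzyloxy)-5-methoxy-2-[2-oxo-2-(3,4,5-trimethoxyphenyl)ethoxy]benzaldehyde (A8) into an acyl-anion equivalent. This adds to the tethered aryl ketone and gives the racemic 3-hydroxychroman-4-one A9.
- For: it is the best precedented of the four, since the intramolecular aldehyde–ketone benzoin of salicylaldehyde-derived keto ethers is an established six-ring closure. A8 comes from one O-alkylation, and the whole route needs about four or five steps. On precedent and step count it is stronger than the chosen route.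
- Against: under amine base the acidic O–CH2–C(=O) methylene of A8 can add to the aldehyde instead (Rap–Stoermer-type condensation to a 2-aroylbenzofuran). A9 carries its hydroxyl on C3, so the chromone is reached only by dehydrating a tertiary alcohol α to a ketone, through a destabilised cation or a hindered sulfonate, with acyloin rearrangement as a competitor. A ring A with differentiated oxygens must again be prepared first.
- In its place the chosen route offers C2 at the aldehyde oxidation level, so that ring C aromatises by simple loss of an alcohol, and a ring A assembled from acyclic parts.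

Key step: step 7

Assumption: the target is achiral, so the sp3 centres that appear between steps 2 and 10 are carried as racemic mixtures of diastereomers and none is controlled.

## Route

Step 1
Reactants: 1 methyl 2-(3,4,5-trimethoxyphenyl)acetate
Product: 2 methyl 3-hydroxy-2-(3,4,5-trimethoxyphenyl)prop-2-enoate (enol form of the α-formyl ester)
Conditions: NaH, HCO2Me, THF, cat. MeOH, 0 °C → rt; aq. HCl
Reagents that add atoms: methyl formate, COC=O
Why: Crossed Claisen condensation (C-formylation) of the arylacetate enolate with a formate that cannot enolise; it is driven by formation of the stabilised enolate of 2.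

Step 2
Reactants: 2 methyl 3-hydroxy-2-(3,4,5-trimethoxyphenyl)prop-2-enoate
Product: 3 methyl 3,3-dimethoxy-2-(3,4,5-trimethoxyphenyl)propanoate (racemic)
Conditions: HC(OMe)3, MeOH, cat. H2SO4, rt → 40 °C; NaHCO3
Reagents that add atoms: trimethyl orthoformate, COC(OC)OC; methanol, CO
Why: Acid-catalysed acetalisation of the formyl tautomer with the orthoformate as water scavenger; mild temperature and neutralisation before concentration keep the acetal from eliminating to the 3-methoxyacrylate.

Step 3
Reactants: 3 methyl 3,3-dimethoxy-2-(3,4,5-trimethoxyphenyl)propanoate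
Product: 4 3,3-dimethoxy-2-(3,4,5-trimethoxyphenyl)propanal (racemic)
Conditions: iBu2AlH, CH2Cl2, −78 °C; MeOH, aq. potassium sodium tartrate (KNaC4H4O6)
Reagents that add atoms: none
Why: Partial ester reduction; the tetrahedral aluminium hemiacetal is held at −78 °C by chelation to the β-methoxy groups and collapses only on work-up. The aldehyde is used crude and at once because its α-hydrogen is acidic.

Step 4
Reactants: 4 3,3-dimethoxy-2-(3,4,5-trimethoxyphenyl)propanal; 5 ethynylmagnesium bromide (HC≡CMgBr)
Product: 6 5,5-dimethoxy-4-(3,4,5-trimethoxyphenyl)pent-1-yn-3-ol (racemic, mixture of diastereomers)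
Conditions: HC≡CMgBr, THF, −78 → −20 °C; aq. NH4Cl
Reagents that add atoms: none
Why: 1,2-Addition of an alkynyl Grignard reagent to the aldehyde at low temperature, where addition should outrun enolisation. The new carbinol centre forms without useful selectivity, which does not matter because it later becomes the C4 carbonyl.

Step 5
Reactants: 6 5,5-dimethoxy-4-(3,4,5-trimethoxyphenyl)pent-1-yn-3-ol
Product: 7 3-(tert-butyldimethylsilyloxy)-5,5-dimethoxy-4-(3,4,5-trimethoxyphenyl)pent-1-yne (mixture of diastereomers)
Conditions: TBSCl, imidazole, cat. DMAP, DMF, rt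
Reagents that add atoms: tert-butyldimethylsilyl chloride, CC(C)(C)[Si](C)(C)Cl
Why: Standard silylation of a secondary propargylic alcohol; the chloride/imidazole system is chosen over the silyl triflate, which would activate the dimethyl acetal.

Step 6
Reactants: 8 tert-butyl vinyl ether; 9 chromium hexacarbonyl Cr(CO)6
Product: 12 pentacarbonyl[(1-tert-butoxyvinyl)(methoxy)carbene]chromium, via 1-tert-butoxyvinyllithium 10 (not isolated), via lithium acylpentacarbonylchromate 11 (not isolated)
Conditions: t-BuLi, THF/pentane, −78 → 0 °C; Cr(CO)6, Et2O, 0 °C → rt; Me3OBF4, CH2Cl2, 0 °C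
Reagents that add atoms: trimethyloxonium tetrafluoroborate, C[O+](C)C.F[B-](F)(F)F
Why: Fischer carbene synthesis: α-lithiation of the enol ether, addition of the vinyllithium to a carbonyl ligand, and O-methylation of the acylchromate by the hard oxonium salt. The α-substituent on the vinyl group should stabilise the zerovalent chromium complex as in the isopropenyl and dihydropyranyl analogues; it is filtered quickly through silica under argon.

Step 7
Reactants: 12 pentacarbonyl[(1-tert-butoxyvinyl)(methoxy)carbene]chromium; 7 3-(tert-butyldimethylsilyloxy)-5,5-dimethoxy-4-(3,4,5-trimethoxyphenyl)pent-1-yne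
Product: 14 5-tert-butoxy-2-[1-(tert-butyldimethylsilyloxy)-3,3-dimethoxy-2-(3,4,5-trimethoxyphenyl)propyl]-4-methoxyphenol (mixture of diastereomers), via tricarbonylchromium arene complex 13 (not isolated)
Conditions: THF (0.05 M), 50 °C, Ar; then air, Et2O, rt
Reagents that add atoms: none
Why: Thermal loss of one CO from 12 lets the alkyne bind and insert into the Cr=C bond to give a vinylcarbene; CO insertion turns this into a chromium-bound dienylketene, which closes ring A by a thermal six-electron electrocyclisation (forming C8–C8a) and enolises to the arene, held as its Cr(CO)3 complex 13. The carbene carbon becomes C6 with its methoxy group, the alkyne carbons become C5 and C4a, the carbonyl ligand becomes C8a with the free hydroxyl, and the alkoxyvinyl carbons become C7 and C8. The closest known reaction type is the Dötz benzannulation of alkenyl(methoxy)carbene complexes of zerovalent chromium with terminal alkynes, cyclic 1-alkoxyvinyl (dihydropyranyl) complexes being the nearest relatives of 12. No stereocentre is formed and the two on the side chain are not touched. The step needs the alkyne to insert with its substituted carbon next to the carbonyl-derived carbon, which the branched propargylic group of 7 against a bare hydrogen at the other terminus secures on steric grounds. It also needs CO insertion to win over five-ring formation, which an alkenyl complex of chromium in a donor solvent favours. Neutral conditions leave acetal, silyl ether and tert-butyl ether alone, and air is used for decomplexation because cerium oxidants would turn the 4-methoxyphenol into a quinone.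

Step 8
Reactants: 14 5-tert-butoxy-2-[1-(tert-butyldimethylsilyloxy)-3,3-dimethoxy-2-(3,4,5-trimethoxyphenyl)propyl]-4-methoxyphenol
Product: 15 7-tert-butoxy-4-(tert-butyldimethylsilyloxy)-2,6-dimethoxy-3-(3,4,5-trimethoxyphenyl)chromane (mixture of diastereomers)
Conditions: PPTS (cat.), CH2Cl2, rt
Reagents that add atoms: none
Why: Intramolecular transacetalisation: the phenol closes on the oxocarbenium ion from the dimethyl acetal in a 6-exo mode. The weak acid should spare the benzylic silyl ether and the aryl tert-butyl ether, and the closure masks the oxidation-prone 4-methoxyphenol.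

Step 9
Reactants: 15 7-tert-butoxy-4-(tert-butyldimethylsilyloxy)-2,6-dimethoxy-3-(3,4,5-trimethoxyphenyl)chromane
Product: 16 7-tert-butoxy-2,6-dimethoxy-3-(3,4,5-trimethoxyphenyl)chroman-4-ol (mixture of diastereomers)
Conditions: Bu4NF, THF, 0 °C → rt
Reagents that add atoms: none
Why: Fluoride cleavage of the Si–O bond; the cyclic mixed acetal and the aryl ethers are inert to fluoride.

Step 10
Reactants: 16 7-tert-butoxy-2,6-dimethoxy-3-(3,4,5-trimethoxyphenyl)chroman-4-ol
Product: 17 7-tert-butoxy-2,6-dimethoxy-3-(3,4,5-trimethoxyphenyl)chroman-4-one (mixture of diastereomers)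
Conditions: Dess–Martin periodinane, NaHCO3, CH2Cl2, 0 °C → rt
Reagents that add atoms: none
Why: Dess–Martin oxidation of a secondary benzylic alcohol under buffered, non-acidic conditions, with no free phenol present. Any early loss of the C2 methoxy group from 17 only anticipates step 11.

Step 11
Reactants: 17 7-tert-butoxy-2,6-dimethoxy-3-(3,4,5-trimethoxyphenyl)chroman-4-one
Product: 18 7-hydroxy-6-methoxy-3-(3,4,5-trimethoxyphenyl)-4H-chromen-4-one
Conditions: CF3CO2H/CH2Cl2 (1:4), 0 °C → rt
Reagents that add atoms: none
Why: Acid-catalysed β-elimination of methanol across C2–C3 gives the conjugated γ-pyranone, and the aryl tert-butyl ether is cleaved through the tert-butyl cation. Aryl methyl ethers do not react with this acid.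

## Compound list

1 | methyl 2-(3,4,5-trimethoxyphenyl)acetate | COC(=O)Cc1cc(OC)c(OC)c(OC)c1 | starting material
2 | methyl 3-hydroxy-2-(3,4,5-trimethoxyphenyl)prop-2-enoate | COC(=O)C(=CO)c1cc(OC)c(OC)c(OC)c1 | intermediate
3 | methyl 3,3-dimethoxy-2-(3,4,5-trimethoxyphenyl)propanoate (racemic) | COC(=O)C(C(OC)OC)c1cc(OC)c(OC)c(OC)c1 | intermediate
4 | 3,3-dimethoxy-2-(3,4,5-trimethoxyphenyl)propanal (racemic) | O=CC(C(OC)OC)c1cc(OC)c(OC)c(OC)c1 | intermediate
5 | ethynylmagnesium bromide | C#C[Mg]Br | starting material
6 | 5,5-dimethoxy-4-(3,4,5-trimethoxyphenyl)pent-1-yn-3-ol (mixture of diastereomers) | C#CC(O)C(C(OC)OC)c1cc(OC)c(OC)c(OC)c1 | intermediate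
7 | 3-(tert-butyldimethylsilyloxy)-5,5-dimethoxy-4-(3,4,5-trimethoxyphenyl)pent-1-yne (mixture of diastereomers) | C#CC(O[Si](C)(C)C(C)(C)C)C(C(OC)OC)c1cc(OC)c(OC)c(OC)c1 | intermediate
8 | tert-butyl vinyl ether | C=COC(C)(C)C | starting material
9 | chromium hexacarbonyl Cr(CO)6 | O=C=[Cr](=C=O)(=C=O)(=C=O)(=C=O)=C=O | starting material
10 | 1-tert-butoxyvinyllithium | [Li]C(=C)OC(C)(C)C | intermediate (not isolated)
11 | lithium pentacarbonyl[(1-tert-butoxyvinyl)oxidocarbene]chromate | [Li+].[O-]C(C(=C)OC(C)(C)C)=[Cr](=C=O)(=C=O)(=C=O)(=C=O)=C=O | intermediate (not isolated)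
12 | pentacarbonyl[(1-tert-butoxyvinyl)(methoxy)carbene]chromium | COC(C(=C)OC(C)(C)C)=[Cr](=C=O)(=C=O)(=C=O)(=C=O)=C=O | intermediate
13 | tricarbonylchromium complex of 14, chromium η6-bound to ring A (drawn as arene plus Cr(CO)3) | Oc1cc(OC(C)(C)C)c(OC)cc1C(O[Si](C)(C)C(C)(C)C)C(C(OC)OC)c1cc(OC)c(OC)c(OC)c1.O=C=[Cr](=C=O)=C=O | intermediate (not isolated)
14 | 5-tert-butoxy-2-[1-(tert-butyldimethylsilyloxy)-3,3-dimethoxy-2-(3,4,5-trimethoxyphenyl)propyl]-4-methoxyphenol (mixture of diastereomers) | Oc1cc(OC(C)(C)C)c(OC)cc1C(O[Si](C)(C)C(C)(C)C)C(C(OC)OC)c1cc(OC)c(OC)c(OC)c1 | intermediate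
15 | 7-tert-butoxy-4-(tert-butyldimethylsilyloxy)-2,6-dimethoxy-3-(3,4,5-trimethoxyphenyl)chromane (mixture of diastereomers) | COC1Oc2cc(OC(C)(C)C)c(OC)cc2C(O[Si](C)(C)C(C)(C)C)C1c1cc(OC)c(OC)c(OC)c1 | intermediate
16 | 7-tert-butoxy-2,6-dimethoxy-3-(3,4,5-trimethoxyphenyl)chroman-4-ol (mixture of diastereomers) | COC1Oc2cc(OC(C)(C)C)c(OC)cc2C(O)C1c1cc(OC)c(OC)c(OC)c1 | intermediate
17 | 7-tert-butoxy-2,6-dimethoxy-3-(3,4,5-trimethoxyphenyl)chroman-4-one (mixture of diastereomers) | COC1Oc2cc(OC(C)(C)C)c(OC)cc2C(=O)C1c1cc(OC)c(OC)c(OC)c1 | intermediate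
18 | 7-hydroxy-6-methoxy-3-(3,4,5-trimethoxyphenyl)-4H-chromen-4-one | COc1cc2c(=O)c(-c3cc(OC)c(OC)c(OC)c3)coc2cc1O | target

## Step count and risk

Total: 11 steps. Longest linear sequence: 10 steps (steps 1–5 and 7–11, from 1); the carbene complex 12 joins after one step.

**Step 7 (key step).** Most likely to go wrong:
- loss of the propargylic silyloxy group from the chromium-bound phenol through o-quinone methide formation;
- oligomerisation of the terminal alkyne by repeated insertion;
- diversion to five-membered rings without CO uptake;
- decomposition of the enol-ether carbene complex before it reacts.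

Fallback, which gives up the ring A construction and uses a bought ring A; it sets out from 1 and comes back at 18. Saponification of 1 (LiOH, THF/H2O) gives 2-(3,4,5-trimethoxyphenyl)acetic acid F1. Friedel–Crafts acylation of commercial 4-methoxybenzene-1,3-diol (COc1ccc(O)cc1O) with F1 in BF3·OEt2 at 80 °C, which goes ortho to one hydroxyl and para to the other, gives the deoxybenzoin 1-(2,4-dihydroxy-5-methoxyphenyl)-2-(3,4,5-trimethoxyphenyl)ethanone F2. One-carbon ring closure with DMF, BF3·OEt2 and MsCl then gives 18.

**Step 6.** Most likely to go wrong: slow or incomplete α-deprotonation of the hindered vinyl ether (lithiation of this particular ether is assumed by analogy with ethyl and methyl vinyl ether), attack of t-BuLi on THF, and hydrolysis of the enol ether of the complex during purification.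

Fallback with a vinyl ether whose α-lithiation is established; it sets out from 9 and 7 and comes back at 18.
- Methoxymethyl vinyl ether F3 (one step by dehydrohalogenation of a 2-haloethyl methoxymethyl ether) is lithiated with s-BuLi in THF at −78 °C, added to 9 and methylated with Me3OBF4 to give pentacarbonyl{methoxy[1-(methoxymethoxy)vinyl]carbene}chromium F4.
- Benzannulation of F4 with 7 as in step 7 gives 2-[1-(tert-butyldimethylsilyloxy)-3,3-dimethoxy-2-(3,4,5-trimethoxyphenyl)propyl]-4-methoxy-5-(methoxymethoxy)phenol F5.
- The conditions of steps 8 to 10 then give 4-(tert-butyldimethylsilyloxy)-2,6-dimethoxy-7-(methoxymethoxy)-3-(3,4,5-trimethoxyphenyl)chromane F6, then 2,6-dimethoxy-7-(methoxymethoxy)-3-(3,4,5-trimethoxyphenyl)chroman-4-ol F7, then 2,6-dimethoxy-7-(methoxymethoxy)-3-(3,4,5-trimethoxyphenyl)chroman-4-one F8.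
- HCl in MeOH at 40 °C eliminates methanol and cleaves the methoxymethyl ether, giving 18.

**Step 4.** Most likely to go wrong: enolisation of the doubly activated α-carbon of 4 by the basic Grignard reagent, followed by β-elimination of methoxide and further addition.

Fallback that forms the C3–C4 bond instead and never passes through 4; it sets out from 1 and comes back at 7.
- The lithium enolate of 1 (LiN(iPr)2, THF, −78 °C) adds to commercial 3-(trimethylsilyl)propynal (C[Si](C)(C)C#CC=O) to give methyl 3-hydroxy-2-(3,4,5-trimethoxyphenyl)-5-(trimethylsilyl)pent-4-ynoate F9.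
- TBSCl/imidazole gives methyl 3-(tert-butyldimethylsilyloxy)-2-(3,4,5-trimethoxyphenyl)-5-(trimethylsilyl)pent-4-ynoate F10.
- iBu2AlH at −78 °C gives 3-(tert-butyldimethylsilyloxy)-2-(3,4,5-trimethoxyphenyl)-5-(trimethylsilyl)pent-4-ynal F11.
- Aprotic acetalisation (MeOSiMe3, cat. Me3SiOTf, CH2Cl2, −78 °C) gives 3-(tert-butyldimethylsilyloxy)-5,5-dimethoxy-4-(3,4,5-trimethoxyphenyl)-1-(trimethylsilyl)pent-1-yne F12.
- K2CO3 in MeOH removes the alkynyl silyl group and gives 7.

**Step 8.** Most likely to go wrong: ionisation of the benzylic silyl ether, which sits ortho to the phenol and para to the tert-butoxy group; elimination of methanol from the acetal without ring closure; or Friedel–Crafts attack of the oxocarbenium ion on the free ring carbon ortho to the side chain.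

Fallback that closes ring C only after C4 is a ketone; it sets out from 14 and comes back at 18.
- MOMCl and iPr2NEt cap the phenol as tert-butyl{1-[4-tert-butoxy-5-methoxy-2-(methoxymethoxy)phenyl]-3,3-dimethoxy-2-(3,4,5-trimethoxyphenyl)propoxy}dimethylsilane F13.
- Bu4NF gives 1-[4-tert-butoxy-5-methoxy-2-(methoxymethoxy)phenyl]-3,3-dimethoxy-2-(3,4,5-trimethoxyphenyl)propan-1-ol F14.
- Dess–Martin oxidation gives 1-[4-tert-butoxy-5-methoxy-2-(methoxymethoxy)phenyl]-3,3-dimethoxy-2-(3,4,5-trimethoxyphenyl)propan-1-one F15.
- Aqueous CF3CO2H in CH2Cl2 removes the methoxymethyl and tert-butyl groups and condenses the freed phenol with the acetal carbon, the classical chromone closure of a 2-hydroxyaryl ketone, giving 18.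

## Further compounds

F1 | step 7 | 2-(3,4,5-trimethoxyphenyl)acetic acid | COc1cc(CC(=O)O)cc(OC)c1OC
F2 | step 7 | 1-(2,4-dihydroxy-5-methoxyphenyl)-2-(3,4,5-trimethoxyphenyl)ethanone | COc1cc(C(=O)Cc2cc(OC)c(OC)c(OC)c2)c(O)cc1O
F3 | step 6 | methoxymethyl vinyl ether | C=COCOC
F4 | step 6 | pentacarbonyl{methoxy[1-(methoxymethoxy)vinyl]carbene}chromium | COCOC(=C)C(OC)=[Cr](=C=O)(=C=O)(=C=O)(=C=O)=C=O
F5 | step 6 | 2-[1-(tert-butyldimethylsilyloxy)-3,3-dimethoxy-2-(3,4,5-trimethoxyphenyl)propyl]-4-methoxy-5-(methoxymethoxy)phenol (mixture of diastereomers) | Oc1cc(OCOC)c(OC)cc1C(O[Si](C)(C)C(C)(C)C)C(C(OC)OC)c1cc(OC)c(OC)c(OC)c1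
F6 | step 6 | 4-(tert-butyldimethylsilyloxy)-2,6-dimethoxy-7-(methoxymethoxy)-3-(3,4,5-trimethoxyphenyl)chromane (mixture of diastereomers) | COCOc1cc2OC(OC)C(c3cc(OC)c(OC)c(OC)c3)C(O[Si](C)(C)C(C)(C)C)c2cc1OC
F7 | step 6 | 2,6-dimethoxy-7-(methoxymethoxy)-3-(3,4,5-trimethoxyphenyl)chroman-4-ol (mixture of diastereomers) | COCOc1cc2OC(OC)C(c3cc(OC)c(OC)c(OC)c3)C(O)c2cc1OC
F8 | step 6 | 2,6-dimethoxy-7-(methoxymethoxy)-3-(3,4,5-trimethoxyphenyl)chroman-4-one (mixture of diastereomers) | COCOc1cc2OC(OC)C(c3cc(OC)c(OC)c(OC)c3)C(=O)c2cc1OC
F9 | step 4 | methyl 3-hydroxy-2-(3,4,5-trimethoxyphenyl)-5-(trimethylsilyl)pent-4-ynoate (mixture of diastereomers) | COC(=O)C(c1cc(OC)c(OC)c(OC)c1)C(O)C#C[Si](C)(C)C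
F10 | step 4 | methyl 3-(tert-butyldimethylsilyloxy)-2-(3,4,5-trimethoxyphenyl)-5-(trimethylsilyl)pent-4-ynoate (mixture of diastereomers) | COC(=O)C(c1cc(OC)c(OC)c(OC)c1)C(O[Si](C)(C)C(C)(C)C)C#C[Si](C)(C)C
F11 | step 4 | 3-(tert-butyldimethylsilyloxy)-2-(3,4,5-trimethoxyphenyl)-5-(trimethylsilyl)pent-4-ynal (mixture of diastereomers) | O=CC(c1cc(OC)c(OC)c(OC)c1)C(O[Si](C)(C)C(C)(C)C)C#C[Si](C)(C)C
F12 | step 4 | 3-(tert-butyldimethylsilyloxy)-5,5-dimethoxy-4-(3,4,5-trimethoxyphenyl)-1-(trimethylsilyl)pent-1-yne (mixture of diastereomers) | COC(OC)C(c1cc(OC)c(OC)c(OC)c1)C(O[Si](C)(C)C(C)(C)C)C#C[Si](C)(C)C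
F13 | step 8 | tert-butyl{1-[4-tert-butoxy-5-methoxy-2-(methoxymethoxy)phenyl]-3,3-dimethoxy-2-(3,4,5-trimethoxyphenyl)propoxy}dimethylsilane (mixture of diastereomers) | COCOc1cc(OC(C)(C)C)c(OC)cc1C(O[Si](C)(C)C(C)(C)C)C(C(OC)OC)c1cc(OC)c(OC)c(OC)c1
F14 | step 8 | 1-[4-tert-butoxy-5-methoxy-2-(methoxymethoxy)phenyl]-3,3-dimethoxy-2-(3,4,5-trimethoxyphenyl)propan-1-ol (mixture of diastereomers) | COCOc1cc(OC(C)(C)C)c(OC)cc1C(O)C(C(OC)OC)c1cc(OC)c(OC)c(OC)c1
F15 | step 8 | 1-[4-tert-butoxy-5-methoxy-2-(methoxymethoxy)phenyl]-3,3-dimethoxy-2-(3,4,5-trimethoxyphenyl)propan-1-one (racemic) | COCOc1cc(OC(C)(C)C)c(OC)cc1C(=O)C(C(OC)OC)c1cc(OC)c(OC)c(OC)c1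
A1 | alternative 1 | 7-(benzyloxy)-6-methoxy-2,2-dimethyl-4H-1,3-benzodioxin-4-one | COc1cc2C(=O)OC(C)(C)Oc2cc1OCc1ccccc1
A2 | alternative 1 | (E)-1,2,3-trimethoxy-5-(2-methoxyethenyl)benzene | CO/C=C/c1cc(OC)c(OC)c(OC)c1
A3 | alternative 1 | racemic trans-7-benzyloxy-2,6-dimethoxy-3-(3,4,5-trimethoxyphenyl)chroman-4-one | COc1cc2c(cc1OCc1ccccc1)O[C@@H](OC)[C@H](c1cc(OC)c(OC)c(OC)c1)C2=O
A4 | alternative 2 | 4,5-bis(benzyloxy)-2-(trimethylsilyl)phenyl trifluoromethanesulfonate | C[Si](C)(C)c1cc(OCc2ccccc2)c(OCc2ccccc2)cc1OS(=O)(=O)C(F)(F)F
A5 | alternative 2 | methyl 3-hydroxy-2-(3,4,5-trimethoxyphenyl)prop-2-enoate (identical with 2) | COC(=O)C(=CO)c1cc(OC)c(OC)c(OC)c1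
A6 | alternative 2 | 6,7-bis(benzyloxy)-3-(3,4,5-trimethoxyphenyl)-4H-chromen-4-one | O=c1c(-c2cc(OC)c(OC)c(OC)c2)coc2cc(OCc3ccccc3)c(OCc3ccccc3)cc12
A7 | alternative 2 | 6,7-dihydroxy-3-(3,4,5-trimethoxyphenyl)-4H-chromen-4-one | O=c1c(-c2cc(OC)c(OC)c(OC)c2)coc2cc(O)c(O)cc12
A8 | alternative 3 | 4-(benzyloxy)-5-methoxy-2-[2-oxo-2-(3,4,5-trimethoxyphenyl)ethoxy]benzaldehyde | COc1cc(C=O)c(OCC(=O)c2cc(OC)c(OC)c(OC)c2)cc1OCc1ccccc1
A9 | alternative 3 | racemic 7-benzyloxy-3-hydroxy-6-methoxy-3-(3,4,5-trimethoxyphenyl)chroman-4-one | COc1cc2c(cc1OCc1ccccc1)OCC(O)(c1cc(OC)c(OC)c(OC)c1)C2=O
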